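**Retrosynthetic overview**
1. No ring is built: both benzene rings are bought in one building block, 3,5-bis(benzyloxy)benzyl bromide 1. All four phenols stay benzylated until the last step (17 ⇐ 15 by one hydrogenation/hydrogenolysis).
2. Ester C–O: 15 ⇐ acid 13 + homoallylic alcohol 8 (Mitsunobu, inversion R → S).
3. Key C–C bond (C3–C4 of 8): aldehyde 6 + allyl unit by Brown asymmetric allylboration, which sets the only stereocentre.
4. 6 ⇐ terminal alkene 4 (oxidative cleavage) ⇐ 1 + oct-7-enylmagnesium bromide 3 (Cu-catalysed benzylic coupling).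
5. 13 ⇐ aldehyde 12 (Pinnick) ⇐ arene 10 (Vilsmeier–Haack) ⇐ 1 + decylmagnesium bromide 9.

Assumption: the stereocentre in the target SMILES is read as R (C4 of the undecan-4-yl group); 1, 2, 9 and (−)-Ipc2B(allyl) (1 M in pentane) are bought.

**Route**

Step 1
Reactants: 1 3,5-bis(benzyloxy)benzyl bromide; 2 8-bromooct-1-ene
Product: 4 1,3-bis(benzyloxy)-5-(non-8-en-1-yl)benzene, via oct-7-enylmagnesium bromide 3 (not isolated)
Conditions: 2 (1.5 equiv), Mg turnings, cat. I2, THF, 40 °C; then 1, Li2CuCl4 (3 mol%), THF, −78 °C → rt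
Reagents that add atoms: none
Why: Kochi-type Cu-catalysed sp3–sp3 cross-coupling, in which the cuprate formed from the alkyl Grignard reagent and catalytic Li2CuCl4 displaces the reactive benzylic bromide at low temperature while the remote terminal alkene and the benzyl ethers are inert.

Step 2
Reactants: 4 1,3-bis(benzyloxy)-5-(non-8-en-1-yl)benzene
Product: 6 8-[3,5-bis(benzyloxy)phenyl]octanal, via 1,2-diol 5 (not isolated)
Conditions: OsO4 (2 mol%), NaIO4 (4 equiv), 2,6-lutidine (2 equiv), 1,4-dioxane/H2O 3:1, rt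
Reagents that add atoms: osmium tetroxide, O=[Os](=O)(=O)=O; sodium periodate, [Na+].[O-]I(=O)(=O)=O
Why: Lemieux–Johnson oxidation, in which OsO4 dihydroxylates only the terminal alkene and NaIO4 cleaves the diol and reoxidises osmium, with 2,6-lutidine suppressing over-oxidation and the aryl benzyl ethers left untouched.

Step 3
Reactants: 6 8-[3,5-bis(benzyloxy)phenyl]octanal
Product: 8 (4R)-11-[3,5-bis(benzyloxy)phenyl]undec-1-en-4-ol, via borinate ester 7 (not isolated)
Conditions: (−)-Ipc2B(allyl) (from (+)-α-pinene, 1 M in pentane, 1.3 equiv), Et2O, −100 °C, 2 h; then 3 M NaOH, 30% H2O2, 0 °C → rt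
Reagents that add atoms: (−)-B-allyldiisopinocampheylborane, C=CCB([C@@H]1C[C@@H]2C[C@H]([C@H]1C)C2(C)C)[C@@H]1C[C@@H]2C[C@H]([C@H]1C)C2(C)C
Why: Brown asymmetric allylboration (carbonyl allylation) through a closed chair transition state, in which the isopinocampheyl groups derived from (+)-α-pinene direct the allyl group to the Si face of the aldehyde and so form the C3–C4 bond with the R configuration (typically ≥94% ee under salt-free conditions at −100 °C).

Step 4
Reactants: 1 3,5-bis(benzyloxy)benzyl bromide; 9 decylmagnesium bromide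
Product: 10 1,3-bis(benzyloxy)-5-undecylbenzene
Conditions: 9 (1.0 M in Et2O, 1.5 equiv), Li2CuCl4 (3 mol%), THF, −78 °C → rt
Reagents that add atoms: none
Why: The same Kochi-type Cu-catalysed coupling of a primary alkyl Grignard reagent with the benzylic bromide, giving the undecyl side chain directly in saturated form.

Step 5
Reactants: 10 1,3-bis(benzyloxy)-5-undecylbenzene
Product: 12 2,4-bis(benzyloxy)-6-undecylbenzaldehyde, via aryl iminium chloride 11 (not isolated)
Conditions: POCl3 (1.5 equiv), DMF, 0 °C → 60 °C; then ice, 2 M NaOH to pH 8, rt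
Reagents that add atoms: N,N-dimethylformamide, CN(C)C=O; water, O
Why: Vilsmeier–Haack formylation, in which the chloroiminium ion attacks the ring position para to one benzyloxy group and ortho to the other (the site between the two benzyloxy groups is more crowded), as known for orcinol diethers.

Step 6
Reactants: 12 2,4-bis(benzyloxy)-6-undecylbenzaldehyde
Product: 13 2,4-bis(benzyloxy)-6-undecylbenzoic acid
Conditions: NaClO2 (3 equiv), NaH2PO4 (3 equiv), 2-methyl-2-butene (10 equiv), t-BuOH/THF/H2O 2:2:1, 0 °C → rt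
Reagents that add atoms: sodium chlorite, [Na+].[O-]Cl=O
Why: Pinnick oxidation, in which buffered chlorous acid oxidises the hindered aryl aldehyde to the acid and 2-methyl-2-butene traps HOCl so that the electron-rich ring is not chlorinated.

Step 7
Reactants: 13 2,4-bis(benzyloxy)-6-undecylbenzoic acid; 8 (4R)-11-[3,5-bis(benzyloxy)phenyl]undec-1-en-4-ol
Product: 15 (4S)-11-[3,5-bis(benzyloxy)phenyl]undec-1-en-4-yl 2,4-bis(benzyloxy)-6-undecylbenzoate, via alkoxyphosphonium carboxylate 14 (not isolated)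
Conditions: PPh3 (1.5 equiv), DIAD (1.5 equiv), toluene, 0 °C → rt
Reagents that add atoms: none
Why: Mitsunobu esterification, in which the hindered 2,6-disubstituted acid acts as a carboxylate nucleophile (its shielded carbonyl is not attacked) and displaces the alkoxyphosphonium group by SN2 with inversion, turning the R carbinol into the S ester.

Step 8
Reactants: 15 (4S)-11-[3,5-bis(benzyloxy)phenyl]undec-1-en-4-yl 2,4-bis(benzyloxy)-6-undecylbenzoate
Product: 17 (4R)-11-(3,5-dihydroxyphenyl)undecan-4-yl 2,4-dihydroxy-6-undecylbenzoate, via saturated tetrabenzyl ester 16 (not isolated)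
Conditions: H2 (1 atm), 10% Pd/C, EtOAc/MeOH 1:1, rt
Reagents that add atoms: none
Why: Catalytic hydrogenation and hydrogenolysis over Pd/C, which first saturates the terminal alkene and then cleaves the four aryl benzyl ethers without touching the secondary alkyl ester or the stereocentre, whose descriptor changes from S to R only because propyl now ranks below the arylheptyl chain.

**Compound list**

1 | 3,5-bis(benzyloxy)benzyl bromide | BrCc1cc(OCc2ccccc2)cc(OCc2ccccc2)c1 | starting material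
2 | 8-bromooct-1-ene | C=CCCCCCCBr | starting material
3 | oct-7-enylmagnesium bromide | C=CCCCCCC[Mg]Br | intermediate
4 | 1,3-bis(benzyloxy)-5-(non-8-en-1-yl)benzene | C=CCCCCCCCc1cc(OCc2ccccc2)cc(OCc2ccccc2)c1 | intermediate
5 | 9-[3,5-bis(benzyloxy)phenyl]nonane-1,2-diol (racemic; both enantiomers give 6) | OCC(O)CCCCCCCc1cc(OCc2ccccc2)cc(OCc2ccccc2)c1 | intermediate
6 | 8-[3,5-bis(benzyloxy)phenyl]octanal | O=CCCCCCCCc1cc(OCc2ccccc2)cc(OCc2ccccc2)c1 | intermediate
7 | (4R)-11-[3,5-bis(benzyloxy)phenyl]undec-1-en-4-yl diisopinocampheylborinate (Ipc groups from (+)-α-pinene) | C=CC[C@H](OB([C@@H]1C[C@@H]2C[C@H]([C@H]1C)C2(C)C)[C@@H]1C[C@@H]2C[C@H]([C@H]1C)C2(C)C)CCCCCCCc1cc(OCc2ccccc2)cc(OCc2ccccc2)c1 | intermediate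
8 | (4R)-11-[3,5-bis(benzyloxy)phenyl]undec-1-en-4-ol | C=CC[C@H](O)CCCCCCCc1cc(OCc2ccccc2)cc(OCc2ccccc2)c1 | intermediate
9 | decylmagnesium bromide | CCCCCCCCCC[Mg]Br | starting material
10 | 1,3-bis(benzyloxy)-5-undecylbenzene | CCCCCCCCCCCc1cc(OCc2ccccc2)cc(OCc2ccccc2)c1 | intermediate
11 | N-{[2,4-bis(benzyloxy)-6-undecylphenyl]methylidene}-N-methylmethanaminium chloride | CCCCCCCCCCCc1cc(OCc2ccccc2)cc(OCc2ccccc2)c1C=[N+](C)C.[Cl-] | intermediate
12 | 2,4-bis(benzyloxy)-6-undecylbenzaldehyde | CCCCCCCCCCCc1cc(OCc2ccccc2)cc(OCc2ccccc2)c1C=O | intermediate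
13 | 2,4-bis(benzyloxy)-6-undecylbenzoic acid | CCCCCCCCCCCc1cc(OCc2ccccc2)cc(OCc2ccccc2)c1C(=O)O | intermediate
14 | {[(4R)-11-[3,5-bis(benzyloxy)phenyl]undec-1-en-4-yl]oxy}triphenylphosphonium 2,4-bis(benzyloxy)-6-undecylbenzoate | C=CC[C@H](O[P+](c1ccccc1)(c1ccccc1)c1ccccc1)CCCCCCCc1cc(OCc2ccccc2)cc(OCc2ccccc2)c1.CCCCCCCCCCCc1cc(OCc2ccccc2)cc(OCc2ccccc2)c1C(=O)[O-] | intermediate
15 | (4S)-11-[3,5-bis(benzyloxy)phenyl]undec-1-en-4-yl 2,4-bis(benzyloxy)-6-undecylbenzoate | CCCCCCCCCCCc1cc(OCc2ccccc2)cc(OCc2ccccc2)c1C(=O)O[C@H](CC=C)CCCCCCCc1cc(OCc2ccccc2)cc(OCc2ccccc2)c1 | intermediate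
16 | (4R)-11-[3,5-bis(benzyloxy)phenyl]undecan-4-yl 2,4-bis(benzyloxy)-6-undecylbenzoate | CCCCCCCCCCCc1cc(OCc2ccccc2)cc(OCc2ccccc2)c1C(=O)O[C@H](CCC)CCCCCCCc1cc(OCc2ccccc2)cc(OCc2ccccc2)c1 | intermediate
17 | (4R)-11-(3,5-dihydroxyphenyl)undecan-4-yl 2,4-dihydroxy-6-undecylbenzoate | CCCCCCCCCCCc1cc(O)cc(O)c1C(=O)O[C@H](CCC)CCCCCCCc1cc(O)cc(O)c1 | target

**Step count and risks**

Total step count: 8. Longest linear sequence: 5 steps (steps 1, 2, 3, 7, 8; the acid branch, steps 4, 5, 6, 7, 8, is equally long).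

First risk, step 1 (the same reaction type is used in step 4). Homocoupling of 1 to the bibenzyl or poor Grignard formation would cut the yield. The fallback replaces the organometallic coupling by a sulfone alkylation and sets out from 1. PhSO2Na in DMF at rt gives 3,5-bis(benzyloxy)benzyl phenyl sulfone F1. n-BuLi in THF at −78 °C gives the α-lithio sulfone F2, which is alkylated with 2 to 1,3-bis(benzyloxy)-5-[1-(phenylsulfonyl)non-8-en-1-yl]benzene F3. Reductive desulfonylation with Mg turnings in MeOH at 50 °C comes back to the route at 4.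

Second risk, step 3. Unbranched aliphatic aldehydes can give an ee short of what a single enantiomer needs; the ee of 8 is checked as its Mosher ester. The fallback sets the stereocentre by kinetic resolution of an epoxide and sets out from 4. mCPBA in CH2Cl2 gives racemic 2-{7-[3,5-bis(benzyloxy)phenyl]heptyl}oxirane F4. Hydrolytic kinetic resolution with (R,R)-(salen)Co(OAc) (trivalent cobalt, 0.5 mol%), 0.55 equiv H2O, THF, rt, is expected to hydrolyse the S epoxide and leave (2R)-2-{7-[3,5-bis(benzyloxy)phenyl]heptyl}oxirane F5 in ≥99% ee; this catalyst sense is from memory and should be confirmed on the first run. Vinylmagnesium bromide with catalytic CuI (copper iodide) in THF at −30 °C opens F5 at the terminal carbon to the bromomagnesium alkoxide F6, and aqueous work-up comes back to the route at 8.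

Third risk, step 7. The hindered acid may react slowly, the homoallylic alcohol may eliminate, or inversion may be incomplete. The fallback is a carboxylate alkylation, still with inversion, and sets out from 8 and 13. MsCl and Et3N in CH2Cl2 at 0 °C turn 8 into (4R)-11-[3,5-bis(benzyloxy)phenyl]undec-1-en-4-yl methanesulfonate F7. Cs2CO3 in DMF turns 13 into cesium 2,4-bis(benzyloxy)-6-undecylbenzoate F8. SN2 displacement of F7 by F8 in DMF at 50 °C comes back to the route at 15.

**Further compounds**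

F1 | step 1 | 3,5-bis(benzyloxy)benzyl phenyl sulfone | O=S(=O)(Cc1cc(OCc2ccccc2)cc(OCc2ccccc2)c1)c1ccccc1
F2 | step 1 | α-lithio derivative of 3,5-bis(benzyloxy)benzyl phenyl sulfone | [Li]C(c1cc(OCc2ccccc2)cc(OCc2ccccc2)c1)S(=O)(=O)c1ccccc1
F3 | step 1 | 1,3-bis(benzyloxy)-5-[1-(phenylsulfonyl)non-8-en-1-yl]benzene (racemic) | C=CCCCCCCC(c1cc(OCc2ccccc2)cc(OCc2ccccc2)c1)S(=O)(=O)c1ccccc1
F4 | step 3 | racemic 2-{7-[3,5-bis(benzyloxy)phenyl]heptyl}oxirane | C1OC1CCCCCCCc1cc(OCc2ccccc2)cc(OCc2ccccc2)c1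
F5 | step 3 | (2R)-2-{7-[3,5-bis(benzyloxy)phenyl]heptyl}oxirane | C1O[C@@H]1CCCCCCCc1cc(OCc2ccccc2)cc(OCc2ccccc2)c1
F6 | step 3 | bromomagnesium (4R)-11-[3,5-bis(benzyloxy)phenyl]undec-1-en-4-olate | C=CC[C@H](O[Mg]Br)CCCCCCCc1cc(OCc2ccccc2)cc(OCc2ccccc2)c1
F7 | step 7 | (4R)-11-[3,5-bis(benzyloxy)phenyl]undec-1-en-4-yl methanesulfonate | C=CC[C@H](OS(C)(=O)=O)CCCCCCCc1cc(OCc2ccccc2)cc(OCc2ccccc2)c1
F8 | step 7 | cesium 2,4-bis(benzyloxy)-6-undecylbenzoate | CCCCCCCCCCCc1cc(OCc2ccccc2)cc(OCc2ccccc2)c1C(=O)[O-].[Cs+]
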